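**Plan**

- Locants follow the target: ring A is the quinone ring (C1–C4, C4a, C8a), ring B the benzenoid ring (C4a–C8a).
- Enabling feature: the quinone carbonyls C4 and C1 sit on the adjacent ring-B atoms C4a and C8a. C8a is flanked by the C8 aryl group, C4a only by C5–H. An aryne C4a≡C8a can therefore take up both ends of a C4–C3–C2(OMe)–C1 unit in one operation with a predictable orientation.
- Retrosynthesis: (a) the two phenolic O–benzyl bonds; (b) ring A at C4–C4a and C1–C8a, back to a 3-arylbenzyne and 3-methoxy-2-silyloxyfuran, with C1–C8a as the ring-closing bond; (c) the aryne back to a 2-(trimethylsilyl)aryl triflate and its phenol; (d) the C8–aryl bond (Suzuki–Miyaura) and the C6–CH2 bond (Negishi), back to 2-bromo-3-methylphenol.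
- Forward: ring B is bought as a cresol and dressed in the order I (C6), benzyl, aryl, Br then SiMe3 (C4a), OTf (C8a). Ring A is then fused on in one step, the hydroquinone is oxidised, and the benzyl ethers are removed last.
- Stereochemistry: the target has no stereocentre and no configurationally stable axis (the C8 aryl ring has no ortho substituent), so nothing has to be set.

Key step: step 8

Remark: 3-methoxyfuran-2(5H)-one (13) is taken to be a purchasable butenolide; 1, 3 and 7 are common catalogue chemicals.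

**Route**

Step 1
Reactants: 1 2-bromo-3-methylphenol
Product: 2 2-bromo-4-iodo-3-methylphenol
Conditions: NIS, TsOH·H2O (cat.), MeCN, 0 °C to rt
Reagents that add atoms: N-iodosuccinimide (NIS), O=C1CCC(=O)N1I
Why: Electrophilic aromatic iodination, which with acid-activated NIS should go para to the hydroxyl group at C4, a position also activated by the ortho methyl group.

Step 2
Reactants: 3 [4-(benzyloxy)-3-methoxyphenyl]methanol
Product: 4 4-(benzyloxy)-3-methoxybenzyl chloride
Conditions: SOCl2, CH2Cl2, 0 °C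
Reagents that add atoms: thionyl chloride, O=S(Cl)Cl
Why: Chlorodehydroxylation of an electron-rich benzylic alcohol through its chlorosulfite, a standard conversion.

Step 3
Reactants: 2 2-bromo-4-iodo-3-methylphenol; 4 4-(benzyloxy)-3-methoxybenzyl chloride
Product: 6 4-[4-(benzyloxy)-3-methoxybenzyl]-2-bromo-3-methylphenol, via benzylzinc chloride 5 (not isolated)
Conditions: 4, Zn dust, LiCl, THF, 25 °C; then 2, Pd(OAc)2, SPhos, THF, 25 °C (slow addition of 5)
Reagents that add atoms: none
Why: Negishi coupling, in which zerovalent palladium should insert into the C–I bond far faster than into the hindered C–Br bond, and slowly added benzylzinc chloride should couple faster than the free phenol protonates it.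

Step 4
Reactants: 6 4-[4-(benzyloxy)-3-methoxybenzyl]-2-bromo-3-methylphenol; 7 [4-(benzyloxy)-3-methoxyphenyl]boronic acid
Product: 8 4-[4-(benzyloxy)-3-methoxybenzyl]-2-[4-(benzyloxy)-3-methoxyphenyl]-3-methylphenol
Conditions: Pd(OAc)2, SPhos, K3PO4, toluene/H2O, 100 °C
Reagents that add atoms: none
Why: Suzuki–Miyaura coupling, in which the bulky electron-rich biaryl phosphine should allow oxidative addition and transmetalation at the di-ortho-substituted bromide while the phenol is tolerated as its phenoxide.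

Step 5
Reactants: 8 4-[4-(benzyloxy)-3-methoxybenzyl]-2-[4-(benzyloxy)-3-methoxyphenyl]-3-methylphenol
Product: 9 4-[4-(benzyloxy)-3-methoxybenzyl]-2-[4-(benzyloxy)-3-methoxyphenyl]-6-bromo-3-methylphenol
Conditions: NBS, i-Pr2NH (cat.), CH2Cl2, 0 °C
Reagents that add atoms: N-bromosuccinimide (NBS), O=C1CCC(=O)N1Br
Why: Amine-catalysed electrophilic ortho-bromination of a phenol, which should be much faster than bromination of the aryl ether rings and can only reach C6, the one free ortho/para position of the phenol ring.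

Step 6
Reactants: 9 4-[4-(benzyloxy)-3-methoxybenzyl]-2-[4-(benzyloxy)-3-methoxyphenyl]-6-bromo-3-methylphenol
Product: 12 4-[4-(benzyloxy)-3-methoxybenzyl]-2-[4-(benzyloxy)-3-methoxyphenyl]-3-methyl-6-(trimethylsilyl)phenyl trifluoromethanesulfonate, via aryl silyl ether 10 (not isolated), via lithium silylphenoxide 11 (not isolated)
Conditions: HMDS, THF, 65 °C; then n-BuLi, THF, −78 °C; then Tf2O, −78 °C to rt
Reagents that add atoms: hexamethyldisilazane (HMDS), C[Si](C)(C)N[Si](C)(C)C; trifluoromethanesulfonic anhydride (Tf2O), O=S(=O)(OS(=O)(=O)C(F)(F)F)C(F)(F)F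
Why: O-silylation, bromine–lithium exchange and 1,3 O-to-C silyl migration (retro-Brook rearrangement) should place SiMe3 on the carbon that bore bromine, and the lithium phenoxide is trapped as the triflate, the standard route to 2-(trimethylsilyl)aryl triflates.

Step 7
Reactants: 13 3-methoxyfuran-2(5H)-one
Product: 14 tert-butyl[(3-methoxyfuran-2-yl)oxy]dimethylsilane
Conditions: TBSOTf, Et3N, CH2Cl2, 0 °C
Reagents that add atoms: tert-butyldimethylsilyl trifluoromethanesulfonate (TBSOTf), CC(C)(C)[Si](C)(C)OS(=O)(=O)C(F)(F)F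
Why: Soft enolisation and O-silylation of a butenolide with a silyl triflate and an amine, the standard preparation of 2-silyloxyfurans.

Step 8
Reactants: 12 4-[4-(benzyloxy)-3-methoxybenzyl]-2-[4-(benzyloxy)-3-methoxyphenyl]-3-methyl-6-(trimethylsilyl)phenyl trifluoromethanesulfonate; 14 tert-butyl[(3-methoxyfuran-2-yl)oxy]dimethylsilane
Product: 19 6-[4-(benzyloxy)-3-methoxybenzyl]-8-[4-(benzyloxy)-3-methoxyphenyl]-2-methoxy-7-methylnaphthalene-1,4-dione, via aryne 15 (not isolated), via cesium furanolate 16 (not isolated), via aryl anion adduct 17 (not isolated), via hydroquinone 18 (not isolated)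
Conditions: 14 (1.5 equiv), CsF, 18-crown-6, THF, 25 °C; then AcOH; then Ag2O, 25 °C
Reagents that add atoms: none
Why: Proposed new method: fluoride strips silicon from both partners to give the C4a≡C8a aryne 15 and the furanolate 16, whose unsubstituted and most nucleophilic C5 (the α-carbon C3 is blocked by OMe) should attack the aryne at C4a, the carbon remote from the C8 aryl group, because that twisted, σ-withdrawing ring shields C8a and stabilises the carbanion developing beside it, the same orientation by which aryl Grignard reagents add to 3-arylbenzynes. The aryl anion 17 then closes ring A by 6-exo-trig addition of C8a to the lactone carbonyl, which forms the C1–C8a bond; the tetrahedral alkoxide collapses with C–O cleavage, the C4 alkoxide tautomerises to hydroquinone 18, and Ag2O oxidises it to the quinone. The closest known reaction types are the Hauser–Kraus-type annulation of 3-cyanophthalide anions with arynes to give anthraquinones and the [4+2] cycloaddition/ring opening of arynes with 2-alkoxyfurans, and a cycloaddition of any still-silylated 14 would pass through the same oxygen-bridged adduct with the same orientation. No stereocentre survives, since the sp3 carbon C4 made in the first bond is flattened on aromatisation. The step needs control over which aryne carbon takes C4 and which takes C1, secured by the aryl group at C8 and the hydrogen at C5 that flank the triple bond, and THF is used because it cannot protonate 17 before it closes.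

Step 9
Reactants: 19 6-[4-(benzyloxy)-3-methoxybenzyl]-8-[4-(benzyloxy)-3-methoxyphenyl]-2-methoxy-7-methylnaphthalene-1,4-dione
Product: 21 larreantin, 6-(4-hydroxy-3-methoxybenzyl)-8-(4-hydroxy-3-methoxyphenyl)-2-methoxy-7-methylnaphthalene-1,4-dione, via leuco hydroquinone 20 (not isolated)
Conditions: H2 (1 atm), Pd/C, EtOAc/MeOH, 25 °C; then air
Reagents that add atoms: none
Why: Hydrogenolysis of the two aryl benzyl ethers over palladium should also reduce the quinone to hydroquinone 20, which air re-oxidises (autoxidation of an electron-rich naphthohydroquinone) while the guaiacol-type phenols stay untouched.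

**Compound list**

1 | 2-bromo-3-methylphenol | Cc1cccc(O)c1Br | starting material
2 | 2-bromo-4-iodo-3-methylphenol | Cc1c(I)ccc(O)c1Br | intermediate
3 | [4-(benzyloxy)-3-methoxyphenyl]methanol | OCc1ccc(OCc2ccccc2)c(OC)c1 | starting material
4 | 4-(benzyloxy)-3-methoxybenzyl chloride | ClCc1ccc(OCc2ccccc2)c(OC)c1 | intermediate
5 | [4-(benzyloxy)-3-methoxybenzyl]zinc chloride | Cl[Zn]Cc1ccc(OCc2ccccc2)c(OC)c1 | intermediate
6 | 4-[4-(benzyloxy)-3-methoxybenzyl]-2-bromo-3-methylphenol | Cc1c(Cc2ccc(OCc3ccccc3)c(OC)c2)ccc(O)c1Br | intermediate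
7 | [4-(benzyloxy)-3-methoxyphenyl]boronic acid | OB(O)c1ccc(OCc2ccccc2)c(OC)c1 | starting material
8 | 4-[4-(benzyloxy)-3-methoxybenzyl]-2-[4-(benzyloxy)-3-methoxyphenyl]-3-methylphenol | Cc1c(Cc2ccc(OCc3ccccc3)c(OC)c2)ccc(O)c1-c1ccc(OCc2ccccc2)c(OC)c1 | intermediate
9 | 4-[4-(benzyloxy)-3-methoxybenzyl]-2-[4-(benzyloxy)-3-methoxyphenyl]-6-bromo-3-methylphenol | Cc1c(Cc2ccc(OCc3ccccc3)c(OC)c2)cc(Br)c(O)c1-c1ccc(OCc2ccccc2)c(OC)c1 | intermediate
10 | {4-[4-(benzyloxy)-3-methoxybenzyl]-2-[4-(benzyloxy)-3-methoxyphenyl]-6-bromo-3-methylphenoxy}trimethylsilane | Cc1c(Cc2ccc(OCc3ccccc3)c(OC)c2)cc(Br)c(O[Si](C)(C)C)c1-c1ccc(OCc2ccccc2)c(OC)c1 | intermediate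
11 | lithium 4-[4-(benzyloxy)-3-methoxybenzyl]-2-[4-(benzyloxy)-3-methoxyphenyl]-3-methyl-6-(trimethylsilyl)phenolate | Cc1c(Cc2ccc(OCc3ccccc3)c(OC)c2)cc([Si](C)(C)C)c([O-])c1-c1ccc(OCc2ccccc2)c(OC)c1.[Li+] | intermediate
12 | 4-[4-(benzyloxy)-3-methoxybenzyl]-2-[4-(benzyloxy)-3-methoxyphenyl]-3-methyl-6-(trimethylsilyl)phenyl trifluoromethanesulfonate | Cc1c(Cc2ccc(OCc3ccccc3)c(OC)c2)cc([Si](C)(C)C)c(OS(=O)(=O)C(F)(F)F)c1-c1ccc(OCc2ccccc2)c(OC)c1 | intermediate
13 | 3-methoxyfuran-2(5H)-one | COC1=CCOC1=O | starting material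
14 | tert-butyl[(3-methoxyfuran-2-yl)oxy]dimethylsilane | COc1ccoc1O[Si](C)(C)C(C)(C)C | intermediate
15 | 5-[4-(benzyloxy)-3-methoxybenzyl]-3-[4-(benzyloxy)-3-methoxyphenyl]-4-methyl-1,2-didehydrobenzene (aryne C4a≡C8a) | CC1=C(c2ccc(OCc3ccccc3)c(OC)c2)C#CC=C1Cc1ccc(OCc2ccccc2)c(OC)c1 | intermediate
16 | cesium 3-methoxyfuran-2-olate | COc1ccoc1[O-].[Cs+] | intermediate
17 | cesium 4-[4-(benzyloxy)-3-methoxybenzyl]-2-[4-(benzyloxy)-3-methoxyphenyl]-6-(4-methoxy-5-oxo-2,5-dihydrofuran-2-yl)-3-methylbenzen-1-ide | COC1=CC(OC1=O)c1cc(Cc2ccc(OCc3ccccc3)c(OC)c2)c(C)c(-c2ccc(OCc3ccccc3)c(OC)c2)[c-]1.[Cs+] | intermediate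
18 | 6-[4-(benzyloxy)-3-methoxybenzyl]-8-[4-(benzyloxy)-3-methoxyphenyl]-2-methoxy-7-methylnaphthalene-1,4-diol | COc1cc(O)c2cc(Cc3ccc(OCc4ccccc4)c(OC)c3)c(C)c(-c3ccc(OCc4ccccc4)c(OC)c3)c2c1O | intermediate
19 | 6-[4-(benzyloxy)-3-methoxybenzyl]-8-[4-(benzyloxy)-3-methoxyphenyl]-2-methoxy-7-methylnaphthalene-1,4-dione | COC1=CC(=O)c2cc(Cc3ccc(OCc4ccccc4)c(OC)c3)c(C)c(-c3ccc(OCc4ccccc4)c(OC)c3)c2C1=O | intermediate
20 | 6-(4-hydroxy-3-methoxybenzyl)-8-(4-hydroxy-3-methoxyphenyl)-2-methoxy-7-methylnaphthalene-1,4-diol | COc1cc(O)c2cc(Cc3ccc(O)c(OC)c3)c(C)c(-c3ccc(O)c(OC)c3)c2c1O | intermediate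
21 | larreantin, 6-(4-hydroxy-3-methoxybenzyl)-8-(4-hydroxy-3-methoxyphenyl)-2-methoxy-7-methylnaphthalene-1,4-dione | COC1=CC(=O)c2cc(Cc3ccc(O)c(OC)c3)c(C)c(-c3ccc(O)c(OC)c3)c2C1=O | target

**Summary**

Total step count: 9. Longest linear sequence: 7 steps (steps 1, 3, 4, 5, 6, 8, 9).

**Steps most likely to fail**

1. Step 8 (Proposed new method).
 - What may go wrong: the furanolate may add through the wrong terminus or to the wrong aryne carbon; the aryl anion may be protonated before it closes onto the lactone carbonyl; the product phenoxide may be O-arylated by a second aryne.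
 - Fallback (known chemistry, regiochemistry fixed by a blocked ortho carbon instead of aryne polarity): it sets out from phenol 8 and returns at hydroquinone 18.
 - 8 is converted with Tf2O and pyridine (CH2Cl2, 0 °C) into the aryl triflate F1.
 - Palladium-catalysed triflate-to-bromide exchange (KBr, Pd2(dba)3, t-BuBrettPhos, toluene, 100 °C) should give the aryl bromide F2.
 - Bromine–lithium exchange (n-BuLi, THF, −78 °C) gives the aryllithium F3. It should add to the more electrophilic carbonyl, the one next to C–OMe, of 3-methoxycyclobut-3-ene-1,2-dione (methyl semisquarate, used as an available reagent) to give the racemic 4-aryl-4-hydroxy-3-methoxycyclobutenone F4.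
 - Heating F4 in p-xylene at about 140 °C should open the four-membered ring to a dienylketene. Its 6π electrocyclisation can engage only C4a, because the other ortho position (C8) carries the aryl group, and tautomerisation gives 18.
 - 18 is oxidised with Ag2O to 19 as in step 8.

2. Step 5.
 - What may go wrong: electrophilic bromine may attack the two benzyloxy(methoxy)aryl rings instead of, or in addition to, the phenol ring.
 - Fallback (directed metalation instead of electrophilic substitution): it sets out from 8 and returns at 12.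
 - O-carbamoylation (ClC(O)NEt2, K2CO3, MeCN, 80 °C) gives the aryl N,N-diethylcarbamate F5.
 - Ortho-lithiation with in situ silylation (LiN(i-Pr)2, Me3SiCl, THF, −78 °C) at the only free ortho position gives the silylated carbamate F6.
 - Reductive carbamate cleavage with Cp2Zr(H)Cl (THF, rt) frees the 2-(trimethylsilyl)phenol F7, and Tf2O with pyridine gives 12.

3. Step 3.
 - What may go wrong: the free phenol may protonate the benzylzinc reagent; the electron-rich benzylic zinc reagent may homocouple; selectivity between C–I and C–Br may be lost.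
 - Fallback (polarity reversal, aryl nucleophile plus aldehyde): it sets out from 2 and returns at 6.
 - 2 is treated with i-PrMgCl·LiCl (2 equiv, THF, −20 °C to rt). The first equivalent deprotonates the phenol and the second exchanges iodine for magnesium, giving the arylmagnesium chloride F8.
 - F8 adds to 4-(benzyloxy)-3-methoxybenzaldehyde to give the racemic diarylmethanol F9.
 - Ionic hydrogenation of this doubly activated benzhydrol (Et3SiH, CF3CO2H, CH2Cl2, 0 °C) gives 6.

**Further compounds**

F1 | step 8 | 4-[4-(benzyloxy)-3-methoxybenzyl]-2-[4-(benzyloxy)-3-methoxyphenyl]-3-methylphenyl trifluoromethanesulfonate | Cc1c(Cc2ccc(OCc3ccccc3)c(OC)c2)ccc(OS(=O)(=O)C(F)(F)F)c1-c1ccc(OCc2ccccc2)c(OC)c1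
F2 | step 8 | 1-bromo-4-[4-(benzyloxy)-3-methoxybenzyl]-2-[4-(benzyloxy)-3-methoxyphenyl]-3-methylbenzene | Cc1c(Cc2ccc(OCc3ccccc3)c(OC)c2)ccc(Br)c1-c1ccc(OCc2ccccc2)c(OC)c1
F3 | step 8 | {4-[4-(benzyloxy)-3-methoxybenzyl]-2-[4-(benzyloxy)-3-methoxyphenyl]-3-methylphenyl}lithium | Cc1c(Cc2ccc(OCc3ccccc3)c(OC)c2)ccc([Li])c1-c1ccc(OCc2ccccc2)c(OC)c1
F4 | step 8 | 4-{4-[4-(benzyloxy)-3-methoxybenzyl]-2-[4-(benzyloxy)-3-methoxyphenyl]-3-methylphenyl}-4-hydroxy-3-methoxycyclobut-2-en-1-one (racemic) | COC1=CC(=O)C1(O)c1ccc(Cc2ccc(OCc3ccccc3)c(OC)c2)c(C)c1-c1ccc(OCc2ccccc2)c(OC)c1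
F5 | step 5 | 4-[4-(benzyloxy)-3-methoxybenzyl]-2-[4-(benzyloxy)-3-methoxyphenyl]-3-methylphenyl N,N-diethylcarbamate | CCN(CC)C(=O)Oc1ccc(Cc2ccc(OCc3ccccc3)c(OC)c2)c(C)c1-c1ccc(OCc2ccccc2)c(OC)c1
F6 | step 5 | 4-[4-(benzyloxy)-3-methoxybenzyl]-2-[4-(benzyloxy)-3-methoxyphenyl]-3-methyl-6-(trimethylsilyl)phenyl N,N-diethylcarbamate | CCN(CC)C(=O)Oc1c([Si](C)(C)C)cc(Cc2ccc(OCc3ccccc3)c(OC)c2)c(C)c1-c1ccc(OCc2ccccc2)c(OC)c1
F7 | step 5 | 4-[4-(benzyloxy)-3-methoxybenzyl]-2-[4-(benzyloxy)-3-methoxyphenyl]-3-methyl-6-(trimethylsilyl)phenol | Cc1c(Cc2ccc(OCc3ccccc3)c(OC)c2)cc([Si](C)(C)C)c(O)c1-c1ccc(OCc2ccccc2)c(OC)c1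
F8 | step 3 | [3-bromo-4-(chloromagnesiooxy)-2-methylphenyl]magnesium chloride | Cc1c([Mg]Cl)ccc(O[Mg]Cl)c1Br
F9 | step 3 | 4-{[4-(benzyloxy)-3-methoxyphenyl](hydroxy)methyl}-2-bromo-3-methylphenol (racemic) | Cc1c(C(O)c2ccc(OCc3ccccc3)c(OC)c2)ccc(O)c1Br
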